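**Strategy.** The route rests on cutting ring A (the tetrahydropyran O2–C1–C11a–C4a–C4–C3, xenicane numbering) into two three-atom pieces: a 1,3-dinucleophile C4/O2 (an enolised formyl ketone that already holds the L-proline-derived side chain) and a 1,3-dielectrophile C4a/C1 (a Morita–Baylis–Hillman carbonate made from (S)-linalool, whose carbinol becomes C7). One cinchona-amine-catalysed allylic alkylation/oxa-Michael [3+3] annulation joins the halves, forms C4–C4a and O2–C1, and sets C4a and C11a. The activating ketone at C12 is then reduced and transposed into the dihydrofuran acetal, the ester at C11 becomes the allyl ketone, and ring-closing metathesis, methylenation and directed epoxidation finish the nine-membered ring.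

Key step: step 11

Numbering used below (xenicane convention): ring A C1H2–O2–C3H(acetal)–C4(=C12)–C4a–C11a; nine-membered ring C4a–C5–C6–C7(CH3 = C18, OH)–C8–C9–C10–C11(=C19H2)–C11a; dihydrofuran C3–C4=C12–C13–O; side chain C14(OH)–C15(OH)(CH3)2.
Assumption: (S)-(+)-linalool is taken as a commercial chiral-pool terpene of high enantiomeric purity.

**Route**

Step 1
Reactants: 1 (S)-(+)-linalool
Product: 2 (3S)-3,7-dimethyl-3-(trimethylsilyloxy)octa-1,6-diene
Conditions: TMSCl, imidazole, DMF, 0 °C to rt
Reagents that add atoms: chlorotrimethylsilane, C[Si](C)(C)Cl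
Why: Silylation of the tertiary alcohol keeps the later aldehyde from closing to a lactol, and a tertiary trimethylsilyl ether is stable to base yet falls off under the mild acid of step 12.

Step 2
Reactants: 2 (3S)-3,7-dimethyl-3-(trimethylsilyloxy)octa-1,6-diene
Product: 3 (4S)-4-methyl-4-(trimethylsilyloxy)hex-5-enal
Conditions: O3 (1.0 equiv), CH2Cl2, −78 °C; Me2S
Reagents that add atoms: ozone, [O-][O+]=O
Why: Ozonolysis with reductive work-up is chemoselective because the electron-rich trisubstituted alkene reacts far faster than the hindered vinyl group.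

Step 3
Reactants: 3 (4S)-4-methyl-4-(trimethylsilyloxy)hex-5-enal; 4 methyl acrylate
Product: 5 methyl (6S)-3-hydroxy-6-methyl-2-methylidene-6-(trimethylsilyloxy)oct-7-enoate (both C3 epimers)
Conditions: DABCO (0.5 equiv), neat methyl acrylate, rt
Reagents that add atoms: none
Why: Morita–Baylis–Hillman reaction of an unhindered aliphatic aldehyde; the uncontrolled carbinol centre is erased in step 11.

Step 4
Reactants: 5 methyl (6S)-3-hydroxy-6-methyl-2-methylidene-6-(trimethylsilyloxy)oct-7-enoate
Product: 6 methyl (6S)-3-(tert-butoxycarbonyloxy)-6-methyl-2-methylidene-6-(trimethylsilyloxy)oct-7-enoate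
Conditions: Boc2O, DMAP (10 mol %), CH2Cl2, 0 °C to rt
Reagents that add atoms: di-tert-butyl dicarbonate, CC(C)(C)OC(=O)OC(=O)OC(C)(C)C
Why: Acylation of the allylic alcohol gives the standard Morita–Baylis–Hillman carbonate, whose leaving group generates its own base on ionisation.

Step 5
Reactants: 7 methyl 2-hydroxy-2-methylpropanoate
Product: 8 methyl 2-methyl-2-(triethylsilyloxy)propanoate
Conditions: TESOTf, 2,6-lutidine, CH2Cl2, 0 °C
Reagents that add atoms: triethylsilyl trifluoromethanesulfonate, CC[Si](CC)(CC)OS(=O)(=O)C(F)(F)F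
Why: The silyl triflate silylates the hindered tertiary alcohol; a tertiary triethylsilyl ether survives the mild acid of step 12 and leaves with fluoride at the end.

Step 6
Reactants: 8 methyl 2-methyl-2-(triethylsilyloxy)propanoate
Product: 9 2-methyl-2-(triethylsilyloxy)propanal
Conditions: iBu2AlH (1.1 equiv), CH2Cl2, −78 °C; aq. potassium sodium tartrate
Reagents that add atoms: none
Why: Half-reduction of an α-silyloxy ester stops at the aldehyde because the tetrahedral aluminium hemiacetal is stable at −78 °C.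

Step 7
Reactants: 9 2-methyl-2-(triethylsilyloxy)propanal; 10 hydroxyacetone
Product: 11 (3S,4R)-3,4-dihydroxy-5-methyl-5-(triethylsilyloxy)hexan-2-one (anti diol)
Conditions: L-proline (30 mol %), DMSO/hydroxyacetone 4:1, rt
Reagents that add atoms: none
Why: Proline-catalysed direct aldol reaction of hydroxyacetone; the hydroxy-enamine reacts at its oxygenated carbon with the non-enolisable aldehyde through the hydrogen-bonded chair transition state, so L-proline sets both centres (future C13 and C14) as the anti diol.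

Step 8
Reactants: 11 (3S,4R)-3,4-dihydroxy-5-methyl-5-(triethylsilyloxy)hexan-2-one
Product: 12 (3S,4R)-4-hydroxy-5-methyl-3,5-bis(triethylsilyloxy)hexan-2-one
Conditions: TESCl (1.05 equiv), imidazole, CH2Cl2, −20 °C
Reagents that add atoms: chlorotriethylsilane, CC[Si](CC)(CC)Cl
Why: The α-keto hydroxyl is the less hindered of the two secondary alcohols (the other is flanked by the quaternary carbon), so one equivalent of silyl chloride at low temperature should take it selectively.

Step 9
Reactants: 12 (3S,4R)-4-hydroxy-5-methyl-3,5-bis(triethylsilyloxy)hexan-2-one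
Product: 13 (3S,4R)-4-(tert-butyldimethylsilyloxy)-5-methyl-3,5-bis(triethylsilyloxy)hexan-2-one
Conditions: TBSOTf, 2,6-lutidine, CH2Cl2, −78 to 0 °C
Reagents that add atoms: tert-butyldimethylsilyl trifluoromethanesulfonate, CC(C)(C)[Si](C)(C)OS(=O)(=O)C(F)(F)F
Why: The silyl triflate protects the hindered hydroxyl as the acid-stable TBS ether, which keeps this oxygen from competing in the ring closure of step 12.

Step 10
Reactants: 13 (3S,4R)-4-(tert-butyldimethylsilyloxy)-5-methyl-3,5-bis(triethylsilyloxy)hexan-2-one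
Product: 14 (1Z,4S,5R)-5-(tert-butyldimethylsilyloxy)-1-hydroxy-6-methyl-4,6-bis(triethylsilyloxy)hept-1-en-3-one (hydroxymethylene ketone, used crude)
Conditions: LiN(iPr)2 (1.1 equiv), THF, −78 °C; HCO2Et, −78 to 0 °C; aq. NH4Cl
Reagents that add atoms: ethyl formate, CCOC=O
Why: Crossed Claisen formylation of the kinetic methyl-side lithium enolate; the product is held as its chelated enolate, which shields the adjacent silyloxy centre from epimerisation.

Step 11
Reactants: 6 methyl (6S)-3-(tert-butoxycarbonyloxy)-6-methyl-2-methylidene-6-(trimethylsilyloxy)oct-7-enoate; 14 (1Z,4S,5R)-5-(tert-butyldimethylsilyloxy)-1-hydroxy-6-methyl-4,6-bis(triethylsilyloxy)hept-1-en-3-one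
Product: 16 methyl (3S,4S)-5-[(2S,3R)-3-(tert-butyldimethylsilyloxy)-4-methyl-2,4-bis(triethylsilyloxy)pentanoyl]-4-[(3S)-3-methyl-3-(trimethylsilyloxy)pent-4-en-1-yl]-3,4-dihydro-2H-pyran-3-carboxylate (3,4-trans), via C-allylated formyl ketone 15 (not isolated)
Conditions: (DHQD)2PHAL (10 mol %), PhMe, 25 °C; then DBU (0.3 equiv), 25 °C
Reagents that add atoms: none
Why: The tertiary amine adds to C1 of 6 in an SN2′ sense and expels tert-butyl carbonate, which loses CO2 and deprotonates 14; the formyl ketone enolate then attacks C4a of the chiral allyl ammonium ion through carbon (second SN2′, C4–C4a bond, giving 15), and the enol oxygen O2 of 15 closes ring A on the regenerated acrylate by a base-mediated 6-endo-trig oxa-Michael addition (O2–C1 bond). The closest known reaction type is the cinchona-amine-catalysed asymmetric allylic alkylation of Morita–Baylis–Hillman carbonates with 1,3-dicarbonyl compounds and its [3+3] annulation variant to pyrans. C4a is set by the catalyst, which shields one face of the ammonium enoate, since the remote centres at C7, C13 and C14 give no useful bias; (DHQD)2PHAL is the series proposed for 4aS, and the sense of induction is assigned by analogy only. C11a is set by thermodynamic protonation of the ester enolate, reversible through retro-oxa-Michael addition, which should place the ester trans to the C4a chain. The step needs C- over O-allylation (soft ammonium enoate, soft dicarbonyl carbon), branched over linear attack (normal for the amine-bound allyl unit) and closure through the formyl and not the ketone oxygen, which the unhindered formyl enol and the conjugated vinylogous-ester product should secure.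

Step 12
Reactants: 16 dihydropyran keto ester (3S,4S)
Product: 18 methyl (2R,4S,5S,7aS)-2-[(1R)-1-(tert-butyldimethylsilyloxy)-2-methyl-2-(triethylsilyloxy)propyl]-4-[(3S)-3-hydroxy-3-methylpent-4-en-1-yl]-4,5,6,7a-tetrahydro-2H-furo[2,3-b]pyran-5-carboxylate, via allylic alcohol 17 (not isolated)
Conditions: NaBH4, CeCl3·7H2O, MeOH, −40 to 0 °C; then PPTS (0.3 equiv), CH2Cl2 co-solvent, 0 °C to rt
Reagents that add atoms: none
Why: Luche 1,2-reduction of the vinylogous-ester carbonyl (C12) spares the methyl ester, and mild acid then ionises the γ-hydroxy enol ether to the conjugated oxocarbenium ion (Stork–Danheiser-type transposition) while methanolysing the secondary TES and tertiary TMS ethers, so that the freed C13 hydroxyl closes the five-membered ring on C3; the new acetal centre is forced to the target configuration (H3 cis to H4a) because the planar dihydrofuran can only be fused to a chair pyran with its oxygen equatorial.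

Step 13
Reactants: 18 bicyclic acetal ester
Product: 20 1-[(2R,4S,5S,7aS)-2-[(1R)-1-(tert-butyldimethylsilyloxy)-2-methyl-2-(triethylsilyloxy)propyl]-4-[(3S)-3-hydroxy-3-methylpent-4-en-1-yl]-4,5,6,7a-tetrahydro-2H-furo[2,3-b]pyran-5-yl]but-3-en-1-one, via Weinreb amide 19 (not isolated)
Conditions: MeNHOMe·HCl, iPrMgCl (excess), THF, −20 °C; then CH2=CHCH2MgBr, −20 to 0 °C
Reagents that add atoms: allylmagnesium bromide, C=CC[Mg]Br
Why: In situ Weinreb amide formation followed by Grignard addition stops at the ketone through the stable magnesium chelate; the free tertiary alcohol is carried as its alkoxide and C11a stays in the favoured trans arrangement.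

Step 14
Reactants: 20 allyl ketone
Product: 21 tricyclic ketone (3S,4aS,7S,8Z,11aS,13R,14R): as 24 but with C11=O in place of C11=C19H2, a (Z)-C8=C9 alkene in place of the epoxide, 14-OTBS and 15-OTES
Conditions: second-generation Hoveyda–Grubbs catalyst RuCl2(H2IMes)(=CH-C6H4-2-OiPr) (10 mol %), 1,4-benzoquinone (20 mol %), PhMe (1 mM), 80 °C
Reagents that add atoms: none
Why: Ring-closing metathesis of the two monosubstituted alkenes, held gauche by the trans-diequatorial C4a and C11a substituents of the chair pyran; the nine-membered ring should form as the Z alkene, the free allylic hydroxyl assists the hindered vinyl group, and benzoquinone suppresses alkene migration.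

Step 15
Reactants: 21 tricyclic ketone
Product: 22 triene (3S,4aS,7S,8Z,11aR,13R,14R): as 24 but with the (Z)-C8=C9 alkene in place of the epoxide, 14-OTBS and 15-OTES
Conditions: Cp2TiMe2 (3 equiv), PhMe/THF, 65 °C, dark
Reagents that add atoms: dimethyltitanocene, [CH3-].[CH3-].[Ti+4].c1cc[cH-]c1.c1cc[cH-]c1
Why: Petasis methylenation is non-basic, so the easily enolised β,γ-unsaturated ketone should be methylenated without epimerisation at C11a or alkene migration.

Step 16
Reactants: 22 triene
Product: 23 14-O-TBS, 15-O-TES ether of 24 (3S,4aS,7S,8R,9R,11aR,13R,14R)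
Conditions: VO(acac)2 (5 mol %), tBuOOH (1.5 equiv), CH2Cl2, 0 °C to rt
Reagents that add atoms: tert-butyl hydroperoxide, CC(C)(C)OO
Why: Hydroxyl-directed epoxidation: the vanadium-bound peroxide is delivered by the tertiary C7 hydroxyl to the adjacent (Z)-C8=C9 alkene on the hydroxyl face, giving the cis-epoxy alcohol as is known for medium-ring allylic alcohols, and leaves the exocyclic and dihydrofuran alkenes untouched.

Step 17
Reactants: 23 bis-silyl ether
Product: 24 target, (3S,4aS,7S,8R,9R,11aR,13R,14R)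
Conditions: Bu4NF (5 equiv), AcOH (5 equiv), THF, 0 °C to rt
Reagents that add atoms: none
Why: Fluoride cleaves the secondary TBS and tertiary TES ethers; acetic acid buffering should keep the epoxy alcohol from Payne rearrangement and the acetal from acid.

**Compound list**

1 | (S)-(+)-linalool | CC(C)=CCC[C@](C)(O)C=C | starting material
2 | (3S)-3,7-dimethyl-3-(trimethylsilyloxy)octa-1,6-diene | CC(C)=CCC[C@](C)(O[Si](C)(C)C)C=C | intermediate
3 | (4S)-4-methyl-4-(trimethylsilyloxy)hex-5-enal | O=CCC[C@](C)(O[Si](C)(C)C)C=C | intermediate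
4 | methyl acrylate | C=CC(=O)OC | starting material
5 | methyl (6S)-3-hydroxy-6-methyl-2-methylidene-6-(trimethylsilyloxy)oct-7-enoate, both C3 epimers | C=C(C(=O)OC)C(O)CC[C@](C)(O[Si](C)(C)C)C=C | intermediate
6 | methyl (6S)-3-(tert-butoxycarbonyloxy)-6-methyl-2-methylidene-6-(trimethylsilyloxy)oct-7-enoate | C=C(C(=O)OC)C(OC(=O)OC(C)(C)C)CC[C@](C)(O[Si](C)(C)C)C=C | intermediate
7 | methyl 2-hydroxy-2-methylpropanoate | COC(=O)C(C)(C)O | starting material
8 | methyl 2-methyl-2-(triethylsilyloxy)propanoate | COC(=O)C(C)(C)O[Si](CC)(CC)CC | intermediate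
9 | 2-methyl-2-(triethylsilyloxy)propanal | O=CC(C)(C)O[Si](CC)(CC)CC | intermediate
10 | hydroxyacetone | CC(=O)CO | starting material
11 | (3S,4R)-3,4-dihydroxy-5-methyl-5-(triethylsilyloxy)hexan-2-one | CC(=O)[C@@H](O)[C@@H](O)C(C)(C)O[Si](CC)(CC)CC | intermediate
12 | (3S,4R)-4-hydroxy-5-methyl-3,5-bis(triethylsilyloxy)hexan-2-one | CC(=O)[C@@H](O[Si](CC)(CC)CC)[C@@H](O)C(C)(C)O[Si](CC)(CC)CC | intermediate
13 | (3S,4R)-4-(tert-butyldimethylsilyloxy)-5-methyl-3,5-bis(triethylsilyloxy)hexan-2-one | CC(=O)[C@@H](O[Si](CC)(CC)CC)[C@@H](O[Si](C)(C)C(C)(C)C)C(C)(C)O[Si](CC)(CC)CC | intermediate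
14 | (1Z,4S,5R)-5-(tert-butyldimethylsilyloxy)-1-hydroxy-6-methyl-4,6-bis(triethylsilyloxy)hept-1-en-3-one | O/C=C\C(=O)[C@@H](O[Si](CC)(CC)CC)[C@@H](O[Si](C)(C)C(C)(C)C)C(C)(C)O[Si](CC)(CC)CC | intermediate
15 | methyl (3R,6S)-3-[(3S,4R)-4-(tert-butyldimethylsilyloxy)-1-formyl-5-methyl-2-oxo-3,5-bis(triethylsilyloxy)hexyl]-6-methyl-2-methylidene-6-(trimethylsilyloxy)oct-7-enoate, epimers at the formyl-bearing carbon, largely enolised | O=CC(C(=O)[C@@H](O[Si](CC)(CC)CC)[C@@H](O[Si](C)(C)C(C)(C)C)C(C)(C)O[Si](CC)(CC)CC)[C@@H](CC[C@](C)(O[Si](C)(C)C)C=C)C(=C)C(=O)OC | intermediate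
16 | methyl (3S,4S)-5-[(2S,3R)-3-(tert-butyldimethylsilyloxy)-4-methyl-2,4-bis(triethylsilyloxy)pentanoyl]-4-[(3S)-3-methyl-3-(trimethylsilyloxy)pent-4-en-1-yl]-3,4-dihydro-2H-pyran-3-carboxylate | C=C[C@@](C)(O[Si](C)(C)C)CC[C@@H]1C(C(=O)[C@@H](O[Si](CC)(CC)CC)[C@@H](O[Si](C)(C)C(C)(C)C)C(C)(C)O[Si](CC)(CC)CC)=COC[C@H]1C(=O)OC | intermediate
17 | allylic alcohol from 16 (C12 carbinol, both epimers; other centres as in 16) | C=C[C@@](C)(O[Si](C)(C)C)CC[C@@H]1C(C(O)[C@@H](O[Si](CC)(CC)CC)[C@@H](O[Si](C)(C)C(C)(C)C)C(C)(C)O[Si](CC)(CC)CC)=COC[C@H]1C(=O)OC | intermediate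
18 | methyl (2R,4S,5S,7aS)-2-[(1R)-1-(tert-butyldimethylsilyloxy)-2-methyl-2-(triethylsilyloxy)propyl]-4-[(3S)-3-hydroxy-3-methylpent-4-en-1-yl]-4,5,6,7a-tetrahydro-2H-furo[2,3-b]pyran-5-carboxylate | C=C[C@@](C)(O)CC[C@@H]2C3=C[C@H]([C@@H](O[Si](C)(C)C(C)(C)C)C(C)(C)O[Si](CC)(CC)CC)O[C@@H]3OC[C@H]2C(=O)OC | intermediate
19 | (2R,4S,5S,7aS)-N-methoxy-N-methyl-5-carboxamide analogue of 18 | C=C[C@@](C)(O)CC[C@@H]2C3=C[C@H]([C@@H](O[Si](C)(C)C(C)(C)C)C(C)(C)O[Si](CC)(CC)CC)O[C@@H]3OC[C@H]2C(=O)N(C)OC | intermediate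
20 | 1-[(2R,4S,5S,7aS)-2-[(1R)-1-(tert-butyldimethylsilyloxy)-2-methyl-2-(triethylsilyloxy)propyl]-4-[(3S)-3-hydroxy-3-methylpent-4-en-1-yl]-4,5,6,7a-tetrahydro-2H-furo[2,3-b]pyran-5-yl]but-3-en-1-one | C=C[C@@](C)(O)CC[C@@H]2C3=C[C@H]([C@@H](O[Si](C)(C)C(C)(C)C)C(C)(C)O[Si](CC)(CC)CC)O[C@@H]3OC[C@H]2C(=O)CC=C | intermediate
21 | tricyclic ketone (3S,4aS,7S,8Z,11aS,13R,14R): C11=O, (Z)-C8=C9, 7-OH, 14-OTBS, 15-OTES | O=C1C/C=C\[C@@](C)(O)CC[C@@H]2C3=C[C@H]([C@@H](O[Si](C)(C)C(C)(C)C)C(C)(C)O[Si](CC)(CC)CC)O[C@@H]3OC[C@@H]12 | intermediate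
22 | triene (3S,4aS,7S,8Z,11aR,13R,14R): C11=C19H2, (Z)-C8=C9, 7-OH, 14-OTBS, 15-OTES | C=C1C/C=C\[C@@](C)(O)CC[C@@H]2C3=C[C@H]([C@@H](O[Si](C)(C)C(C)(C)C)C(C)(C)O[Si](CC)(CC)CC)O[C@@H]3OC[C@@H]12 | intermediate
23 | 14-O-(tert-butyldimethylsilyl)-15-O-(triethylsilyl) ether of 24 | C=C1C[C@H]2O[C@H]2[C@@](C)(O)CC[C@@H]2C3=C[C@H]([C@@H](O[Si](C)(C)C(C)(C)C)C(C)(C)O[Si](CC)(CC)CC)O[C@@H]3OC[C@@H]12 | intermediate
24 | target (3S,4aS,7S,8R,9R,11aR,13R,14R), CNP0281409.2 | C=C1C[C@H]2O[C@H]2[C@@](C)(O)CC[C@@H]2C3=C[C@H]([C@@H](O)C(C)(C)O)O[C@@H]3OC[C@@H]12 | target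

**Count**

Total steps: 17. Longest linear sequence: 13 (steps 5–17).

**Steps most likely to fail**

1. Step 11. The catalyst may fail to control the C4a face with an aliphatic carbonate and an acidic acyclic formyl ketone. The enolate may also react through oxygen, or the ring may close through the ketone oxygen. If the sense of induction is opposite, the pseudo-enantiomeric (DHQ)2PHAL is used. The fallback moves the stereocontrol from the catalyst to a separation. From 6 and 14, achiral DABCO (20 mol %) in toluene followed by DBU should give 16 together with its C4a/C11a epimer, methyl (3R,4R)-dihydropyran keto ester F1. The two are diastereomers because of the remote centres at C7, C13 and C14; they are separated by chromatography and the route is rejoined at 16.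

2. Step 12. Under acid the oxocarbenium ion may lose the C13 proton, or the product acetal may ionise and aromatise to the furan. The mixture may also stall at methyl acetals or E-configured open forms. The fallback replaces acid by a neutral palladium-catalysed Ferrier-type allylic substitution. From 16, Luche reduction gives 17, which is isolated. Methyl chloroformate and pyridine convert it into the allylic methyl carbonate F2. HF·pyridine buffered with pyridine (THF, 0 °C) removes the secondary TES and tertiary TMS groups to give the diol carbonate F3. Zerovalent palladium (Pd2(dba)3, PPh3, THF) ionises the carbonate to the alkoxy-substituted π-allyl complex, which the C13 hydroxyl attacks at C3 to give 18.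

3. Step 14. Oligomerisation may outrun closure of the nine-membered ring, the allyl double bond may migrate into conjugation with the ketone, or the ketone may chelate the ruthenium carbene. The fallback takes the ring closure off the β,γ-unsaturated ketone. From 20, NaBH4 (MeOH, 0 °C) gives the homoallylic alcohols F4. Ring-closing metathesis under the same dilution on this sp3 carbinol gives the cyclononenols F5. Dess–Martin periodinane (NaHCO3, CH2Cl2) re-oxidises F5 to 21.

Further compounds
F1 | step 11 | methyl (3R,4R)-5-[(2S,3R)-3-(tert-butyldimethylsilyloxy)-4-methyl-2,4-bis(triethylsilyloxy)pentanoyl]-4-[(3S)-3-methyl-3-(trimethylsilyloxy)pent-4-en-1-yl]-3,4-dihydro-2H-pyran-3-carboxylate | C=C[C@@](C)(O[Si](C)(C)C)CC[C@H]1C(C(=O)[C@@H](O[Si](CC)(CC)CC)[C@@H](O[Si](C)(C)C(C)(C)C)C(C)(C)O[Si](CC)(CC)CC)=COC[C@@H]1C(=O)OC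
F2 | step 12 | allylic methyl carbonate of 17 | C=C[C@@](C)(O[Si](C)(C)C)CC[C@@H]1C(C(OC(=O)OC)[C@@H](O[Si](CC)(CC)CC)[C@@H](O[Si](C)(C)C(C)(C)C)C(C)(C)O[Si](CC)(CC)CC)=COC[C@H]1C(=O)OC
F3 | step 12 | diol carbonate (free C13 and C7 hydroxyls) | C=C[C@@](C)(O)CC[C@@H]1C(C(OC(=O)OC)[C@@H](O)[C@@H](O[Si](C)(C)C(C)(C)C)C(C)(C)O[Si](CC)(CC)CC)=COC[C@H]1C(=O)OC
F4 | step 14 | homoallylic alcohols from 20 (both C11 epimers) | C=C[C@@](C)(O)CC[C@@H]2C3=C[C@H]([C@@H](O[Si](C)(C)C(C)(C)C)C(C)(C)O[Si](CC)(CC)CC)O[C@@H]3OC[C@H]2C(O)CC=C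
F5 | step 14 | (8Z)-cyclononenols, C11 carbinol analogues of 21 | OC1C/C=C\[C@@](C)(O)CC[C@@H]2C3=C[C@H]([C@@H](O[Si](C)(C)C(C)(C)C)C(C)(C)O[Si](CC)(CC)CC)O[C@@H]3OC[C@@H]12
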